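The γ-lactone (ring atoms O1, C2, C3, C4, C5) is disconnected at C3–C4. The route exploits that the quaternary C5 carries the ring oxygen and sits next to the exocyclic secondary carbinol: C5, O1 and C4 are stored as a 2,2-disubstituted oxirane, and C3 and C2 as an acetate on the carbinol oxygen. One base treatment makes the acetate enolate close a six-membered lactone by attack on the oxirane CH2 (the C3–C4 bond); the released C5 alkoxide then takes over the acyl group, contracting to the γ-lactone and freeing the carbinol. The epoxy acetate comes from (S)-linalool; a final cross-metathesis adds the furyl diene.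

Key step: step 6

Remark: (S)-(+)-linalool (coriandrol) is assumed to be purchasable in high enantiomeric purity; its carbinol centre becomes the tertiary allylic carbinol of the target unchanged.

Step 1
Reactants: 1 (S)-(+)-linalool, (3S)-3,7-dimethylocta-1,6-dien-3-ol
Product: 2 triethyl{[(3S)-3,7-dimethylocta-1,6-dien-3-yl]oxy}silane
Conditions: Et3SiOTf, 2,6-lutidine, CH2Cl2, −78 → 0 °C
Reagents that add atoms: triethylsilyl trifluoromethanesulfonate, CC[Si](CC)(CC)OS(=O)(=O)C(F)(F)F
Why: Silylation of the hindered tertiary allylic alcohol with a silyl triflate masks the hydroxyl that would otherwise open the later 6,7-epoxide to a tetrahydrofuran, and leaves the stereocentre untouched.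

Step 2
Reactants: 2 triethyl{[(3S)-3,7-dimethylocta-1,6-dien-3-yl]oxy}silane
Product: 3 (3R)-2,2-dimethyl-3-[(3S)-3-methyl-3-(triethylsilyloxy)pent-4-en-1-yl]oxirane
Conditions: D-fructose-derived Shi ketone (0.3 equiv), KHSO5 (as Oxone), K2CO3, Bu4NHSO4, MeCN/CH2(OMe)2/aq. Na2B4O7 buffer, 0 °C
Reagents that add atoms: potassium peroxymonosulfate, OOS(=O)(=O)[O-].[K+]
Why: Shi asymmetric epoxidation by the chiral dioxirane attacks only the electron-rich trisubstituted alkene and, through its spiro transition state, should set the oxirane CH centre as R under reagent control.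

Step 3
Reactants: 3 (3R)-2,2-dimethyl-3-[(3S)-3-methyl-3-(triethylsilyloxy)pent-4-en-1-yl]oxirane
Product: 4 (3R,6S)-2,6-dimethyl-6-(triethylsilyloxy)octa-1,7-dien-3-ol
Conditions: Et2AlCl, lithium 2,2,6,6-tetramethylpiperidide (from the amine and n-BuLi), toluene, 0 °C; aq. potassium sodium tartrate
Reagents that add atoms: none
Why: Aluminium amide-mediated isomerisation of a trisubstituted epoxide to an allylic alcohol removes a proton from a geminal methyl group in a syn-elimination and gives the isopropenyl carbinol with the C–O stereocentre retained.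

Step 4
Reactants: 4 (3R,6S)-2,6-dimethyl-6-(triethylsilyloxy)octa-1,7-dien-3-ol
Product: 5 (1R,4S)-4-methyl-1-[(2S)-2-methyloxiran-2-yl]-4-(triethylsilyloxy)hex-5-en-1-ol
Conditions: VO(acac)2 (cat.), t-BuOOH, CH2Cl2, 0 °C → rt
Reagents that add atoms: tert-butyl hydroperoxide, CC(C)(C)OO
Why: Hydroxyl-directed vanadium-catalysed epoxidation of a 2-substituted secondary allylic alcohol reacts through the conformer in which the carbinol hydrogen eclipses the alkene methyl group (A1,2 strain), so oxygen should be delivered anti to the chain to give the erythro epoxy alcohol with the (2S)-oxirane centre, while the silyl-protected vinyl group is not directed and stays intact.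

Step 5
Reactants: 5 (1R,4S)-4-methyl-1-[(2S)-2-methyloxiran-2-yl]-4-(triethylsilyloxy)hex-5-en-1-ol
Product: 6 (1R,4S)-4-methyl-1-[(2S)-2-methyloxiran-2-yl]-4-(triethylsilyloxy)hex-5-en-1-yl acetate
Conditions: Ac2O, Et3N, DMAP (cat.), CH2Cl2, 0 °C → rt
Reagents that add atoms: acetic anhydride, CC(=O)OC(C)=O
Why: DMAP-catalysed acetylation of the only free hydroxyl places the two-carbon nucleophile precursor next to the oxirane under conditions that spare the epoxide.

Step 6
Reactants: 6 (1R,4S)-4-methyl-1-[(2S)-2-methyloxiran-2-yl]-4-(triethylsilyloxy)hex-5-en-1-yl acetate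
Product: 9 (5S)-5-[(1R,4S)-1-hydroxy-4-methyl-4-(triethylsilyloxy)hex-5-en-1-yl]-5-methyloxolan-2-one, via lithium ester enolate 7 (not isolated), via six-membered lactone lithium alkoxide 8 (not isolated)
Conditions: LiN(SiMe3)2 (1.3 equiv), THF, −78 → 0 °C; aq. NH4Cl
Reagents that add atoms: none
Why: Proposed new method: LiN(SiMe3)2 forms the lithium enolate 7 of the acetate, whose α-carbon (future C3) attacks the oxirane CH2 (future C4) anti to its C–O bond through a chair-like six-atom array, the same six atoms as in an Ireland–Claisen transition state with the strained oxirane in place of the alkene, so that ring strain release drives the C–C bond formation and gives alkoxide 8; the closest known reaction types are the Stork epoxynitrile cyclisation with its ester-enolate variants and the intermolecular lactone synthesis from ester enolates and epoxides, neither of which has the enolate tethered through the ester oxygen. The six-membered lactone closes by a 6-(enolendo)-exo-tet alkylation (endo mode with respect to the oxirane, both of its carbons entering the ring), and the γ-lactone then closes by 5-exo-trig attack of the tertiary C5 alkoxide on the lactone carbonyl with expulsion of the secondary alkoxide (O-to-O acyl transfer). No stereocentre is created, since both carbons of the new bond are methylene groups, and the C5 and carbinol configurations fixed in steps 2 and 4 survive because no bond to either centre is broken. The step needs attack at the oxirane CH2 and not at the fully substituted oxirane carbon, which steric blocking and the disfavoured 5-(enolendo) alternative secure, and C- over O-alkylation, which lithium in THF at low temperature favours. The acyl shift is pulled forward by the lower strain of the γ-lactone and the lower basicity of the secondary alkoxide.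

Step 7
Reactants: 9 (5S)-5-[(1R,4S)-1-hydroxy-4-methyl-4-(triethylsilyloxy)hex-5-en-1-yl]-5-methyloxolan-2-one
Product: 10 (5S)-5-[(1R,4S)-1,4-dihydroxy-4-methylhex-5-en-1-yl]-5-methyloxolan-2-one
Conditions: HF·pyridine, pyridine, THF, 0 °C → rt
Reagents that add atoms: none
Why: Buffered fluoride desilylation should cleave the tertiary triethylsilyl ether without opening the lactone or ionising the tertiary allylic alcohol, and any residual six-membered lactone should converge on the γ-lactone.

Step 8
Reactants: 11 furan-3-carbaldehyde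
Product: 12 3-ethenylfuran
Conditions: Ph3PCH3Br, KOtBu, THF, 0 °C → rt; product kept as a distilled THF solution
Reagents that add atoms: methyltriphenylphosphonium bromide, C[P+](c1ccccc1)(c1ccccc1)c1ccccc1.[Br-]
Why: Wittig methylenation of the non-enolisable heteroaryl aldehyde with the unstabilised ylide gives the vinylfuran.

Step 9
Reactants: 13 pent-1-en-4-yne
Product: 15 (1E)-1-iodo-2-methylpenta-1,4-diene, via alkenyldimethylalane 14 (not isolated)
Conditions: Me3Al (2 equiv), Cp2ZrCl2 (cat.), CH2Cl2, 0 °C → rt; then I2, THF, −30 → 0 °C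
Reagents that add atoms: trimethylaluminium, C[Al](C)C; iodine, II
Why: Negishi zirconium-catalysed methylalumination adds methyl and aluminium syn across the terminal alkyne with aluminium on the terminal carbon, and iodinolysis with retention gives the E-alkenyl iodide, the isolated alkene reacting far more slowly than the alkyne.

Step 10
Reactants: 12 3-ethenylfuran; 15 (1E)-1-iodo-2-methylpenta-1,4-diene
Product: 17 3-[(3E)-4-methylhepta-3,6-dien-1-yl]furan, via alkyl-9-BBN borane 16 (not isolated)
Conditions: 9-BBN, THF, 0 °C → rt; then 15, Pd(dppf)Cl2 (cat.), AsPh3, Cs2CO3, DMF/H2O, rt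
Reagents that add atoms: none
Why: Anti-Markovnikov hydroboration of the vinyl group with 9-BBN followed by B-alkyl Suzuki–Miyaura coupling joins the sp3 carbon to the alkenyl iodide with retention of the E geometry.

Step 11
Reactants: 10 (5S)-5-[(1R,4S)-1,4-dihydroxy-4-methylhex-5-en-1-yl]-5-methyloxolan-2-one; 17 3-[(3E)-4-methylhepta-3,6-dien-1-yl]furan
Product: 18 (5S)-5-[(1R,4S,5E,8E)-11-(furan-3-yl)-1,4-dihydroxy-4,8-dimethylundeca-5,8-dien-1-yl]-5-methyloxolan-2-one
Conditions: second-generation Hoveyda–Grubbs catalyst RuCl2(H2IMes)(=CH-C6H4-2-OiPr) (cat.), 1,4-benzoquinone (cat.), 17 in excess, CH2Cl2, 40 °C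
Reagents that add atoms: none
Why: Olefin cross-metathesis between the unhindered terminal alkene of 17 and the vinyl group on the free tertiary allylic carbinol of 10 should give the E-disubstituted alkene, the quaternary allylic centre disfavouring the Z isomer, while the trisubstituted alkene, furan and lactone are inert to the ruthenium carbene.

Compound list
1 | (S)-(+)-linalool, (3S)-3,7-dimethylocta-1,6-dien-3-ol | C=C[C@@](C)(O)CCC=C(C)C | starting material
2 | triethyl{[(3S)-3,7-dimethylocta-1,6-dien-3-yl]oxy}silane | C=C[C@@](C)(O[Si](CC)(CC)CC)CCC=C(C)C | intermediate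
3 | (3R)-2,2-dimethyl-3-[(3S)-3-methyl-3-(triethylsilyloxy)pent-4-en-1-yl]oxirane | C=C[C@@](C)(O[Si](CC)(CC)CC)CC[C@H]1OC1(C)C | intermediate
4 | (3R,6S)-2,6-dimethyl-6-(triethylsilyloxy)octa-1,7-dien-3-ol | C=C[C@@](C)(O[Si](CC)(CC)CC)CC[C@@H](O)C(C)=C | intermediate
5 | (1R,4S)-4-methyl-1-[(2S)-2-methyloxiran-2-yl]-4-(triethylsilyloxy)hex-5-en-1-ol | C=C[C@@](C)(O[Si](CC)(CC)CC)CC[C@@H](O)[C@]1(C)CO1 | intermediate
6 | (1R,4S)-4-methyl-1-[(2S)-2-methyloxiran-2-yl]-4-(triethylsilyloxy)hex-5-en-1-yl acetate | C=C[C@@](C)(O[Si](CC)(CC)CC)CC[C@@H](OC(C)=O)[C@]1(C)CO1 | intermediate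
7 | lithium enolate of acetate 6 | C=C[C@@](C)(O[Si](CC)(CC)CC)CC[C@@H](OC(=C)[O-])[C@]1(C)CO1.[Li+] | intermediate (not isolated)
8 | lithium alkoxide of (5S,6R)-5-hydroxy-5-methyl-6-[(3S)-3-methyl-3-(triethylsilyloxy)pent-4-en-1-yl]oxan-2-one | C=C[C@@](C)(O[Si](CC)(CC)CC)CC[C@H]1OC(=O)CC[C@]1(C)[O-].[Li+] | intermediate (not isolated)
9 | (5S)-5-[(1R,4S)-1-hydroxy-4-methyl-4-(triethylsilyloxy)hex-5-en-1-yl]-5-methyloxolan-2-one | C=C[C@@](C)(O[Si](CC)(CC)CC)CC[C@@H](O)[C@]1(C)CCC(=O)O1 | intermediate
10 | (5S)-5-[(1R,4S)-1,4-dihydroxy-4-methylhex-5-en-1-yl]-5-methyloxolan-2-one | C=C[C@@](C)(O)CC[C@@H](O)[C@]1(C)CCC(=O)O1 | intermediate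
11 | furan-3-carbaldehyde | O=Cc1ccoc1 | starting material
12 | 3-ethenylfuran | C=Cc1ccoc1 | intermediate
13 | pent-1-en-4-yne | C#CCC=C | starting material
14 | dimethyl[(1E)-2-methylpenta-1,4-dien-1-yl]alumane | C=CC/C(C)=C/[Al](C)C | intermediate (not isolated)
15 | (1E)-1-iodo-2-methylpenta-1,4-diene | C=CC/C(C)=C/I | intermediate
16 | 9-[2-(furan-3-yl)ethyl]-9-borabicyclo[3.3.1]nonane | C(Cc1ccoc1)B1C2CCCC1CCC2 | intermediate (not isolated)
17 | 3-[(3E)-4-methylhepta-3,6-dien-1-yl]furan | C=CC/C(C)=C/CCc1ccoc1 | intermediate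
18 | (5S)-5-[(1R,4S,5E,8E)-11-(furan-3-yl)-1,4-dihydroxy-4,8-dimethylundeca-5,8-dien-1-yl]-5-methyloxolan-2-one | C/C(=C\CCc1ccoc1)C/C=C/[C@@](C)(O)CC[C@@H](O)[C@]1(C)CCC(=O)O1 | target

Total step count: 11. Longest linear sequence: 8 steps (steps 1–7 and 11).

Steps most likely to fail

Step 6 (proposed new method). The ester enolate may fragment to ketene and alkoxide on warming, alkylate on oxygen, or open the oxirane too slowly in the geometrically demanding endo mode. The fallback sets out from allylic alcohol 4 and comes back at lactone 9. A Johnson–Claisen rearrangement of 4 (triethyl orthoacetate, catalytic propionic acid, 140 °C) should give the E-configured unsaturated ester ethyl (4E,8S)-4,8-dimethyl-8-(triethylsilyloxy)deca-4,9-dienoate F1; the carbinol centre is sacrificed and the chair transition state sets the E-trisubstituted alkene. Shi epoxidation of the trisubstituted alkene with the D-fructose-derived ketone should then give ethyl 3-{(2R,3R)-2-methyl-3-[(3S)-3-methyl-3-(triethylsilyloxy)pent-4-en-1-yl]oxiran-2-yl}propanoate F2. Saponification (LiOH, THF/H2O) gives 3-{(2R,3R)-2-methyl-3-[(3S)-3-methyl-3-(triethylsilyloxy)pent-4-en-1-yl]oxiran-2-yl}propanoic acid F3. On mild acidification (camphorsulfonic acid, CH2Cl2) the carboxyl group should open the oxirane 5-exo at the tertiary carbon with inversion, which gives 9 with the same (5S) and carbinol (R) configuration.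

Step 11. Self-metathesis of the diene may outrun cross-metathesis at the hindered vinyl carbinol, and ruthenium hydride species may move the skipped diene into conjugation. The fallback sets out from diol lactone 10 (with borane 16 for the partner) and comes back at target 18. Cross-metathesis of 10 with vinylboronic acid pinacol ester (same ruthenium catalyst) should give the E-alkenylboronate (5S)-5-[(1R,4S,5E)-1,4-dihydroxy-4-methyl-6-(4,4,5,5-tetramethyl-1,3,2-dioxaborolan-2-yl)hex-5-en-1-yl]-5-methyloxolan-2-one F4. Separately, borane 16 is coupled with commercial (E)-3-iodo-2-methylprop-2-en-1-ol (Pd(dppf)Cl2, Cs2CO3) to give (2E)-5-(furan-3-yl)-2-methylpent-2-en-1-ol F5, and an Appel reaction (CBr4, PPh3) converts it into 3-[(3E)-5-bromo-4-methylpent-3-en-1-yl]furan F6. Suzuki–Miyaura allyl–alkenyl coupling of F4 with F6 (Pd(PPh3)4, CsF, THF) at the primary allylic terminus should form the skipped diene and give 18.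

Step 3. The aluminium amide may remove a proton on the methylene side instead of from the methyl group, or the Lewis acid may trigger a hydride shift of the oxirane to a ketone. The fallback sets out from silyl ether 2 and comes back at epoxy alcohol 5, bypassing steps 2–4. A Schenck ene reaction of 2 with singlet oxygen (O2, tetraphenylporphyrin, visible light, CH2Cl2) should give, beside its tertiary regioisomer, the secondary allylic hydroperoxide (3RS,6S)-2,6-dimethyl-6-(triethylsilyloxy)octa-1,7-dien-3-yl hydroperoxide F7. Reduction with PPh3 gives the epimeric alcohols (3RS,6S)-2,6-dimethyl-6-(triethylsilyloxy)octa-1,7-dien-3-ol F8. Sharpless kinetic-resolution epoxidation (Ti(OiPr)4, D-(−)-diisopropyl tartrate, t-BuOOH, 4 Å sieves, −20 °C) should epoxidise the (3R)-epimer fast and erythro-selectively to 5 and leave the (3S)-epimer, at the cost of at most half of the material.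

Further compounds
F1 | step 6 | ethyl (4E,8S)-4,8-dimethyl-8-(triethylsilyloxy)deca-4,9-dienoate | CCOC(=O)CC/C(C)=C/CC[C@](C)(O[Si](CC)(CC)CC)C=C
F2 | step 6 | ethyl 3-{(2R,3R)-2-methyl-3-[(3S)-3-methyl-3-(triethylsilyloxy)pent-4-en-1-yl]oxiran-2-yl}propanoate | CCOC(=O)CC[C@@]1(C)O[C@@H]1CC[C@](C)(O[Si](CC)(CC)CC)C=C
F3 | step 6 | 3-{(2R,3R)-2-methyl-3-[(3S)-3-methyl-3-(triethylsilyloxy)pent-4-en-1-yl]oxiran-2-yl}propanoic acid | OC(=O)CC[C@@]1(C)O[C@@H]1CC[C@](C)(O[Si](CC)(CC)CC)C=C
F4 | step 11 | (5S)-5-[(1R,4S,5E)-1,4-dihydroxy-4-methyl-6-(4,4,5,5-tetramethyl-1,3,2-dioxaborolan-2-yl)hex-5-en-1-yl]-5-methyloxolan-2-one | CC1(C)OB(/C=C/[C@@](C)(O)CC[C@@H](O)[C@]2(C)CCC(=O)O2)OC1(C)C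
F5 | step 11 | (2E)-5-(furan-3-yl)-2-methylpent-2-en-1-ol | OC/C(C)=C/CCc1ccoc1
F6 | step 11 | 3-[(3E)-5-bromo-4-methylpent-3-en-1-yl]furan | BrC/C(C)=C/CCc1ccoc1
F7 | step 3 | (3RS,6S)-2,6-dimethyl-6-(triethylsilyloxy)octa-1,7-dien-3-yl hydroperoxide | C=C[C@@](C)(O[Si](CC)(CC)CC)CCC(OO)C(C)=C
F8 | step 3 | (3RS,6S)-2,6-dimethyl-6-(triethylsilyloxy)octa-1,7-dien-3-ol | C=C[C@@](C)(O[Si](CC)(CC)CC)CCC(O)C(C)=C
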